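**Retrosynthetic overview**
1. Target 11 is the C2-symmetric, all-trans head-to-head [2+2] dimer of a single alkene. The C2 axis passes through the midpoints of cyclobutane bonds C1–C2 and C3–C4, so cutting these two bonds gives two identical imidazole–CH=CH–CH2–NH–CO–pyrrole chains.
2. Each 2-aminoimidazole is carried as an imidazo[1,2-a]pyrimidine, a temporary pyrimidine ring spanning one ring N and the 2-NH2. This turns the alkene into a sensitisable 2-alkenyl-azaarene, and hydrazine removes the mask in the last step.
3. Enabling feature: in each half, the basic imidazole N beside the alkene-bearing ring carbon and the amide N–H/pyrrole N–H pair at the far end of the C3 chain can clamp one chiral phosphate next to the C=C. With the C2 symmetry, this allows an enantioselective homodimerisation that forms both C–C bonds and all four stereocentres.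
4. Monomer 9 comes from imidazole annulation of 2-aminopyrimidine with 1,3-dichloroacetone, Arbuzov/HWE extension with N-Boc-glycinal, and acyl transfer from 2-(trichloroacetyl)pyrrole.
5. Ring order: pyrrole and the temporary pyrimidine are bought, the imidazole is closed in step 1, and the cyclobutane is closed last in step 5.

Key step: step 5

Assumption: the sense of induction of the chiral acid on this substrate class cannot be read from precedent, so the route is written for whichever of the two equally available TRIP enantiomers gives the (1R,2R,3S,4S) product. The aminoimidazole N–H tautomers interconvert freely.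

Step 1
Reactants: 1 2-aminopyrimidine; 2 1,3-dichloroacetone
Product: 3 2-(chloromethyl)imidazo[1,2-a]pyrimidine
Conditions: DME, rt; then EtOH, reflux; aq NaHCO3
Reagents that add atoms: none
Why: In this Tschitschibabin-type annulation the ring N of 1 is alkylated by one CH2Cl arm of symmetric 2 and the exocyclic NH2 condenses with the ketone, which closes the imidazole ring with the second CH2Cl arm at C2 and creates no stereocentre.

Step 2
Reactants: 3 2-(chloromethyl)imidazo[1,2-a]pyrimidine
Product: 4 diethyl (imidazo[1,2-a]pyrimidin-2-ylmethyl)phosphonate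
Conditions: P(OEt)3 (neat, excess), NaI (10 mol %), 120 °C
Reagents that add atoms: triethyl phosphite, CCOP(OCC)OCC
Why: This is a Michaelis–Arbuzov reaction of an activated heterobenzylic chloride, in which iodide catalysis and excess phosphite should outrun self-quaternisation at N1.

Step 3
Reactants: 4 diethyl (imidazo[1,2-a]pyrimidin-2-ylmethyl)phosphonate; 5 tert-butyl (2-oxoethyl)carbamate (N-Boc-glycinal)
Product: 6 tert-butyl [(E)-3-(imidazo[1,2-a]pyrimidin-2-yl)prop-2-en-1-yl]carbamate
Conditions: KOtBu (1.05 equiv), THF, −20 °C; then 5, −20 °C → rt
Reagents that add atoms: none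
Why: Horner–Wadsworth–Emmons olefination of a heterobenzylic phosphonate anion with an aliphatic aldehyde should give the conjugated E alkene, and any Z isomer is harmless because step 5 does not depend on alkene geometry.

Step 4
Reactants: 6 tert-butyl [(E)-3-(imidazo[1,2-a]pyrimidin-2-yl)prop-2-en-1-yl]carbamate; 7 2,2,2-trichloro-1-(1H-pyrrol-2-yl)ethan-1-one
Product: 9 N-[(E)-3-(imidazo[1,2-a]pyrimidin-2-yl)prop-2-en-1-yl]-1H-pyrrole-2-carboxamide, via allylic amine 8 (not isolated)
Conditions: TFA/CH2Cl2 1:4, 0 °C → rt; evaporate; then 7, iPr2NEt, DMF, rt
Reagents that add atoms: none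
Why: Boc acidolysis is followed by haloform-type N-acylation, in which the trichloromethyl ketone transfers the pyrrole-2-carbonyl group only to the primary aliphatic amine and needs no pyrrole N protection.

Step 5
Reactants: 9 N-[(E)-3-(imidazo[1,2-a]pyrimidin-2-yl)prop-2-en-1-yl]-1H-pyrrole-2-carboxamide (two molecules)
Product: 10 N,N′-{[(1R,2R,3S,4S)-3,4-bis(imidazo[1,2-a]pyrimidin-2-yl)cyclobutane-1,2-diyl]bis(methylene)}bis(1H-pyrrole-2-carboxamide), all-trans, C2-symmetric
Conditions: TRIP (20 mol %, enantiomer chosen for the (1R,2R,3S,4S) dimer), [Ir(ppy)2(dtbbpy)]PF6 (1 mol %), CH2Cl2/PhMe 1:1, 0.2 M, Ar, 450 nm LED, −40 °C; aq NaHCO3 wash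
Reagents that add atoms: none
Why: Proposed new method: the phosphoric acid protonates N1 of 9, which should lower the triplet energy of the 2-alkenyl-azaarene chromophore so that the moderate-energy Ir sensitiser transfers its triplet energy only to bound substrate, and the twisted triplet then adds through Cβ (the alkene CH next to CH2N) to Cβ′ of a ground-state molecule of 9 to give a 1,4-diradical. The closest known reaction types are the acid-free, racemic Ir-sensitised head-to-head photodimerisation of alkenyl-imidazo[1,2-a]pyrimidines and the chiral-phosphoric-acid/Ir-sensitised enantioselective [2+2] photocycloaddition of acyclic 2-vinylpyridines, whose merger into an enantioselective homodimerisation has not been shown. The cyclobutane closes stepwise as a formal [2+2], with the intermolecular Cβ–Cβ′ bond first and, after intersystem crossing, recombination of the two heterobenzylic radicals (Cα–Cα′, collapse of the 1,4-diradical). The two CH2N-bearing centres (R,R) arise in the first bond, because the phosphate is held by N1–H+ and by the amide N–H/pyrrole N–H cleft of the same molecule, the allyl chain wraps around the anion, one triisopropylphenyl wing covers one alkene face so the partner attacks the open face, and the unlike diradical, which could close only to a cis-1,2 product, should fragment back to 9. The two heteroaryl-bearing centres (S,S) are set at ring closure under substrate control, since the freely rotating radical centres close with each heteroaryl trans to both neighbours in the least strained all-trans array. The step needs head-to-head regioselectivity (secured by heterobenzylic stabilisation of both spins), reaction of bound over free substrate (secured by the energy gating, the low temperature and the short life of an unbound acyclic triplet, which only relaxes by E/Z isomerisation) and independence of alkene geometry (secured because E and Z isomers enter the same triplet and diradical, making the step stereoconvergent).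

Step 6
Reactants: 10 N,N′-{[(1R,2R,3S,4S)-3,4-bis(imidazo[1,2-a]pyrimidin-2-yl)cyclobutane-1,2-diyl]bis(methylene)}bis(1H-pyrrole-2-carboxamide)
Product: 11 N,N′-{[(1R,2R,3S,4S)-3,4-bis(2-amino-1H-imidazol-4-yl)cyclobutane-1,2-diyl]bis(methylene)}bis(1H-pyrrole-2-carboxamide) (target)
Conditions: N2H4·H2O (excess), EtOH, 100 °C, sealed tube
Reagents that add atoms: none
Why: In this known hydrazinolysis of imidazo[1,2-a]pyrimidines, hydrazine adds to the electron-poor pyrimidine ring and leaves with C5–C6–C7 as pyrazole, so N8 remains as the 2-NH2 and N4 as the imidazole N–H on both halves at once, while the secondary pyrrole carboxamides and the four non-acidic cyclobutane C–H centres should stay untouched.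

**Compound list**
1 | 2-aminopyrimidine | Nc1ncccn1 | starting material
2 | 1,3-dichloroacetone | ClCC(=O)CCl | starting material
3 | 2-(chloromethyl)imidazo[1,2-a]pyrimidine | ClCc1cn2cccnc2n1 | intermediate
4 | diethyl (imidazo[1,2-a]pyrimidin-2-ylmethyl)phosphonate | CCOP(=O)(Cc1cn2cccnc2n1)OCC | intermediate
5 | tert-butyl (2-oxoethyl)carbamate | CC(C)(C)OC(=O)NCC=O | starting material
6 | tert-butyl [(E)-3-(imidazo[1,2-a]pyrimidin-2-yl)prop-2-en-1-yl]carbamate | CC(C)(C)OC(=O)NC/C=C/c1cn2cccnc2n1 | intermediate
7 | 2,2,2-trichloro-1-(1H-pyrrol-2-yl)ethan-1-one | O=C(c1ccc[nH]1)C(Cl)(Cl)Cl | starting material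
8 | (E)-3-(imidazo[1,2-a]pyrimidin-2-yl)prop-2-en-1-amine | NC/C=C/c1cn2cccnc2n1 | intermediate
9 | N-[(E)-3-(imidazo[1,2-a]pyrimidin-2-yl)prop-2-en-1-yl]-1H-pyrrole-2-carboxamide | O=C(NC/C=C/c1cn2cccnc2n1)c1ccc[nH]1 | intermediate
10 | N,N′-{[(1R,2R,3S,4S)-3,4-bis(imidazo[1,2-a]pyrimidin-2-yl)cyclobutane-1,2-diyl]bis(methylene)}bis(1H-pyrrole-2-carboxamide) | n1c2ncccn2cc1[C@H]3[C@H](CNC(=O)c4ccc[nH]4)[C@@H](CNC(=O)c4ccc[nH]4)[C@@H]3c1cn2cccnc2n1 | intermediate
11 | N,N′-{[(1R,2R,3S,4S)-3,4-bis(2-amino-1H-imidazol-4-yl)cyclobutane-1,2-diyl]bis(methylene)}bis(1H-pyrrole-2-carboxamide) | Nc1ncc([C@H]2[C@H](CNC(=O)c3ccc[nH]3)[C@@H](CNC(=O)c3ccc[nH]3)[C@@H]2c2cnc(N)[nH]2)[nH]1 | target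

Total step count: 6. Longest linear sequence: 6 steps (1 → 3 → 4 → 6 → 9 → 10 → 11).

**Steps most likely to fail**

Step 5. Several processes could erode the enantioselectivity or stall the reaction:
- unbound 9 could be sensitised and dimerise without facial control;
- the more basic product could sequester the acid and stop turnover;
- the substrate could fall out of solution at low temperature;
- the face shielding could be too weak.

The fallback uses known chemistry and replaces asymmetric induction by resolution. It sets out from 9. Acid-free sensitised dimerisation (Ir(ppy)3, MeOH, blue LED, rt) should give the racemic all-trans head-to-head dimer, that is 10 together with its mirror image, the (1S,2S,3R,4R)-dimer F1. The two are separated by preparative chromatography on a polysaccharide chiral stationary phase (SFC), and the route is rejoined at 10.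

Step 3. The basic phosphonate anion could enolise or self-condense aldehyde 5, and excess base could move the new double bond towards the enecarbamate. The fallback inverts the order of alkene and imidazole construction. It sets out from 5 and 1.
- A base-free Wittig reaction of 5 with the commercial stabilised ylide 1-chloro-3-(triphenylphosphoranylidene)propan-2-one (ClCC(=O)C=P(c1ccccc1)(c1ccccc1)c1ccccc1; CH2Cl2, rt) should give tert-butyl [(E)-5-chloro-4-oxopent-2-en-1-yl]carbamate F2.
- Tschitschibabin-type annulation of F2 with 1 (NaHCO3, cat. NaI, EtOH, 70 °C) closes the imidazole ring with the alkenyl chain at C2.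

The route is rejoined at 6, and steps 1–3 are replaced.

Step 6. Opening of the second pyrimidine ring could be slow enough that forcing conditions are needed, under which hydrazine begins to cleave the pyrrole carboxamides. The fallback changes the order of events so that no acyl pyrrole meets hydrazine. It sets out from 6.
- The cycloaddition is run on 6 under the conditions of step 5, with the carbamate N–H as the second anchor for the phosphate, to give the bis-carbamate dimer F3.
- Hydrazinolysis, which can now be forced, gives the bis(2-aminoimidazole) bis-carbamate F4.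
- TFA/CH2Cl2 liberates the tetraamine F5.
- Acylation with 7 (2 equiv, iPr2NEt, DMF, rt) occurs selectively at the two primary aliphatic amines, a known selectivity in the presence of free 2-aminoimidazoles.

The route is rejoined at 11.

**Further compounds**
F1 | step 5 | N,N′-{[(1S,2S,3R,4R)-3,4-bis(imidazo[1,2-a]pyrimidin-2-yl)cyclobutane-1,2-diyl]bis(methylene)}bis(1H-pyrrole-2-carboxamide) | n1c2ncccn2cc1[C@@H]3[C@@H](CNC(=O)c4ccc[nH]4)[C@H](CNC(=O)c4ccc[nH]4)[C@H]3c1cn2cccnc2n1
F2 | step 3 | tert-butyl [(E)-5-chloro-4-oxopent-2-en-1-yl]carbamate | CC(C)(C)OC(=O)NC/C=C/C(=O)CCl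
F3 | step 6 | di-tert-butyl {[(1R,2R,3S,4S)-3,4-bis(imidazo[1,2-a]pyrimidin-2-yl)cyclobutane-1,2-diyl]bis(methylene)}dicarbamate | n1c2ncccn2cc1[C@H]3[C@H](CNC(=O)OC(C)(C)C)[C@@H](CNC(=O)OC(C)(C)C)[C@@H]3c1cn2cccnc2n1
F4 | step 6 | di-tert-butyl {[(1R,2R,3S,4S)-3,4-bis(2-amino-1H-imidazol-4-yl)cyclobutane-1,2-diyl]bis(methylene)}dicarbamate | Nc1ncc([C@H]2[C@H](CNC(=O)OC(C)(C)C)[C@@H](CNC(=O)OC(C)(C)C)[C@@H]2c2cnc(N)[nH]2)[nH]1
F5 | step 6 | 4,4′-[(1S,2S,3R,4R)-3,4-bis(aminomethyl)cyclobutane-1,2-diyl]bis(1H-imidazol-2-amine) | Nc1ncc([C@H]2[C@H](CN)[C@@H](CN)[C@@H]2c2cnc(N)[nH]2)[nH]1
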